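**Retrosynthetic overview**
- Ring B (the dihydropyranone) is closed last, by acid cyclodehydration of a δ-hydroxy tricarbonyl compound (the C2 hydroxyl onto the C8a enol/ketone carbon, forming O1–C8a).
- The tricarbonyl compound comes from a lactone carrying a dithiane-masked C4 ketone and a C8a carbinol, by oxidation and thioacetal hydrolysis.
- Key union (C4–C4a): 1,4-addition of a lithiated dithiane (fragment A, the C10 acyl-anion piece) to an unsaturated δ-lactone (fragment B, the C15 piece), with the enolate oxidised at C8a in the same flask.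
- Fragment A comes from (R)-epichlorohydrin, 1-bromohexane and 1,3-dithiane; fragment B from (S)-2-(but-3-en-1-yl)oxirane, oct-1-ene and ethyl propiolate.
- Ring order: ring A (δ-lactone) is made before the coupling; ring B is made in the final step.

Assumption: (R)-epichlorohydrin and (S)-2-(but-3-en-1-yl)oxirane are bought as single enantiomers.

**Fragment A**

Step 1
Reactants: 1 1-bromohexane; 2 (R)-epichlorohydrin, (2R)-2-(chloromethyl)oxirane
Product: 4 (2R)-1-chlorononan-2-ol, via hexylmagnesium bromide 3 (not isolated)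
Conditions: Mg, THF, 40 °C; then 2, CuI (5 mol%), THF, −40 → 0 °C; aq. NH4Cl
Reagents that add atoms: none
Why: Copper-catalysed Grignard opening of the epoxide (SN2 at the unsubstituted ring carbon) is much faster than displacement of the primary chloride, so the C–O stereocentre of 2 is carried over untouched as the future C2 (R).

Step 2
Reactants: 4 (2R)-1-chlorononan-2-ol
Product: 5 (2R)-2-heptyloxirane
Conditions: NaOH (powdered), Et2O, rt
Reagents that add atoms: none
Why: Intramolecular Williamson etherification of the chlorohydrin alkoxide closes the epoxide at the CH2Cl carbon, so the stereocentre is not involved and stays (R).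

Step 3
Reactants: 6 1,3-dithiane; 5 (2R)-2-heptyloxirane
Product: 8 (2R)-1-(1,3-dithian-2-yl)nonan-2-ol, via 2-lithio-1,3-dithiane 7 (not isolated)
Conditions: n-BuLi, THF, −30 °C; then 5, −30 → 0 °C; aq. NH4Cl
Reagents that add atoms: none
Why: Corey–Seebach umpolung, in which the lithiated dithiane opens the terminal epoxide by SN2 at CH2, so the carbinol centre keeps its (R) configuration.

Step 4
Reactants: 8 (2R)-1-(1,3-dithian-2-yl)nonan-2-ol
Product: 9 tert-butyl{[(2R)-1-(1,3-dithian-2-yl)nonan-2-yl]oxy}dimethylsilane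
Conditions: TBSCl, imidazole, DMF, rt
Reagents that add atoms: tert-butyldimethylsilyl chloride, CC(C)(C)[Si](C)(C)Cl
Why: Imidazole-promoted silylation protects the secondary alcohol as a base-stable silyl ether so that the dithiane C–H can be metalated later; no stereocentre is touched.

**Fragment B**

Step 5
Reactants: 10 (2S)-2-(but-3-en-1-yl)oxirane; 11 oct-1-ene
Product: 12 (2S)-2-[(3E)-dec-3-en-1-yl]oxirane (E/Z mixture, E major)
Conditions: second-generation Grubbs catalyst RuCl2(=CHPh)(PCy3)(H2IMes) (2 mol%), 11 (4 equiv), CH2Cl2, 40 °C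
Reagents that add atoms: none
Why: Olefin cross-metathesis of two unhindered terminal alkenes is driven by loss of ethene and by the excess of 11, the epoxide is inert to the ruthenium carbene, and the alkene geometry is irrelevant because the double bond is hydrogenated next.

Step 6
Reactants: 12 (2S)-2-[(3E)-dec-3-en-1-yl]oxirane
Product: 13 (2S)-2-decyloxirane
Conditions: H2 (1 atm), 5% Pt/C, EtOAc, rt
Reagents that add atoms: none
Why: Heterogeneous catalytic hydrogenation of the disubstituted alkene is far faster on platinum than hydrogenolysis of an unactivated alkyl epoxide, and the stereocentre is not involved.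

Step 7
Reactants: 14 ethyl propiolate; 13 (2S)-2-decyloxirane
Product: 16 ethyl (5S)-5-hydroxypentadec-2-ynoate, via lithium ethyl propiolate 15 (not isolated)
Conditions: n-BuLi, THF, −78 °C; BF3·OEt2; then 13, −78 °C; aq. NH4Cl
Reagents that add atoms: none
Why: Yamaguchi–Hirao alkynylation, in which the BF3-activated epoxide is opened at its terminal carbon by the lithium alkynide at −78 °C where the metalated propiolate is stable, so the carbinol centre stays (S).

Step 8
Reactants: 16 ethyl (5S)-5-hydroxypentadec-2-ynoate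
Product: 18 (6S)-6-decyl-5,6-dihydro-2H-pyran-2-one, via Z-hydroxy enoate 17 (not isolated)
Conditions: H2 (1 atm), Pd/CaCO3 poisoned with Pb(OAc)2 (Lindlar catalyst), quinoline, EtOAc, rt; then PPTS (cat.), PhMe, 60 °C
Reagents that add atoms: none
Why: Lindlar semihydrogenation gives the cis-enoate, whose geometry places the hydroxyl next to the ester so that lactonisation (transesterification) closes ring A without touching the (S) centre.

**Union and endgame**

Step 9
Reactants: 9 tert-butyl{[(2R)-1-(1,3-dithian-2-yl)nonan-2-yl]oxy}dimethylsilane; 18 (6S)-6-decyl-5,6-dihydro-2H-pyran-2-one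
Product: 21 (3R,4S,6S)-6-decyl-3-hydroxy-4-{2-[(2R)-2-(tert-butyldimethylsilyloxy)nonyl]-1,3-dithian-2-yl}tetrahydro-2H-pyran-2-one, via lithiated dithiane 19 (not isolated), via lithium lactone enolate 20 (not isolated)
Conditions: t-BuLi, THF–HMPA (10:1), −78 °C; then 18, −78 °C, 1 h; then (camphorsulfonyl)oxaziridine, −78 → −30 °C; aq. NH4Cl
Reagents that add atoms: (camphorsulfonyl)oxaziridine (either enantiomer), CC1(C)C2CCC13CS(=O)(=O)N4OC34C2
Why: In HMPA the solvent-separated dithiane anion adds to the unsaturated lactone in Michael fashion (Corey–Seebach acyl-anion 1,4-addition) anti to the C6 decyl group, and the resulting lactone enolate is hydroxylated by the N-sulfonyloxaziridine (Davis oxidation) anti to the new C4 substituent; both new centres (expected 3R,4S) are erased later, so their ratio does not matter.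

Step 10
Reactants: 21 (3R,4S,6S)-6-decyl-3-hydroxy-4-{2-[(2R)-2-(tert-butyldimethylsilyloxy)nonyl]-1,3-dithian-2-yl}tetrahydro-2H-pyran-2-one
Product: 23 (6S)-6-decyl-3-hydroxy-4-{2-[(2R)-2-(tert-butyldimethylsilyloxy)nonyl]-1,3-dithian-2-yl}-5,6-dihydro-2H-pyran-2-one, via keto tautomer 22 (not isolated)
Conditions: (COCl)2, DMSO, CH2Cl2, −78 °C; then Et3N, −78 → 0 °C
Reagents that add atoms: none
Why: Swern oxidation converts the secondary α-hydroxy lactone into the α-keto lactone without affecting the thioacetal or the silyl ether, and the ketone tautomerises to the conjugated enol, which removes the C3 and C4 stereocentres.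

Step 11
Reactants: 23 (6S)-6-decyl-3-hydroxy-4-{2-[(2R)-2-(tert-butyldimethylsilyloxy)nonyl]-1,3-dithian-2-yl}-5,6-dihydro-2H-pyran-2-one
Product: 24 (6S)-4-[(3R)-3-(tert-butyldimethylsilyloxy)decanoyl]-6-decyl-3-hydroxy-5,6-dihydro-2H-pyran-2-one
Conditions: Hg(ClO4)2, CaCO3, THF–H2O (5:1), 0 °C → rt
Reagents that add atoms: water, O
Why: Thiophilic mercuric-salt hydrolysis of the thioacetal (Corey–Seebach unmasking) is non-oxidative and buffered, so it frees the C4 ketone without attacking the enol, the lactone or the silyl ether.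

Step 12
Reactants: 24 (6S)-4-[(3R)-3-(tert-butyldimethylsilyloxy)decanoyl]-6-decyl-3-hydroxy-5,6-dihydro-2H-pyran-2-one
Product: 27 (2R,6S)-6-decyl-2-heptyl-2,3,5,6-tetrahydropyrano[3,4-b]pyran-4,8-dione, via hydroxy tricarbonyl 25 (not isolated), via bicyclic hemiketal 26 (not isolated)
Conditions: 48% aq. HF, MeCN, 0 °C → rt
Reagents that add atoms: none
Why: Desilylation frees the C2 hydroxyl, which adds to the electrophilic C8a carbonyl to give a six-membered hemiketal that loses water under acid (cyclodehydration of a δ-hydroxy 1,3-dicarbonyl to a 2,3-dihydro-4H-pyran-4-one); the C2–O bond is never broken, so (R) is retained, and C6 (S) is untouched.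

**Compound list**

1 | 1-bromohexane | CCCCCCBr | starting material
2 | (R)-epichlorohydrin, (2R)-2-(chloromethyl)oxirane | ClC[C@H]1CO1 | starting material
3 | hexylmagnesium bromide | CCCCCC[Mg]Br | intermediate
4 | (2R)-1-chlorononan-2-ol | ClC[C@H](O)CCCCCCC | intermediate
5 | (2R)-2-heptyloxirane | CCCCCCC[C@@H]1CO1 | intermediate
6 | 1,3-dithiane | C1CSCSC1 | starting material
7 | 2-lithio-1,3-dithiane | [Li]C1SCCCS1 | intermediate
8 | (2R)-1-(1,3-dithian-2-yl)nonan-2-ol | CCCCCCC[C@@H](O)CC1SCCCS1 | intermediate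
9 | tert-butyl{[(2R)-1-(1,3-dithian-2-yl)nonan-2-yl]oxy}dimethylsilane | CCCCCCC[C@@H](O[Si](C)(C)C(C)(C)C)CC1SCCCS1 | intermediate
10 | (2S)-2-(but-3-en-1-yl)oxirane | C=CCC[C@H]1CO1 | starting material
11 | oct-1-ene | C=CCCCCCC | starting material
12 | (2S)-2-[(3E)-dec-3-en-1-yl]oxirane (E shown; E/Z mixture) | CCCCCC/C=C/CC[C@H]1CO1 | intermediate
13 | (2S)-2-decyloxirane | CCCCCCCCCC[C@H]1CO1 | intermediate
14 | ethyl propiolate (ethyl prop-2-ynoate) | C#CC(=O)OCC | starting material
15 | ethyl 3-lithioprop-2-ynoate | [Li]C#CC(=O)OCC | intermediate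
16 | ethyl (5S)-5-hydroxypentadec-2-ynoate | CCCCCCCCCC[C@H](O)CC#CC(=O)OCC | intermediate
17 | ethyl (2Z,5S)-5-hydroxypentadec-2-enoate | CCCCCCCCCC[C@H](O)C/C=C\C(=O)OCC | intermediate
18 | (6S)-6-decyl-5,6-dihydro-2H-pyran-2-one | CCCCCCCCCC[C@H]1CC=CC(=O)O1 | intermediate
19 | {2-[(2R)-2-(tert-butyldimethylsilyloxy)nonyl]-1,3-dithian-2-yl}lithium | CCCCCCC[C@@H](O[Si](C)(C)C(C)(C)C)CC1([Li])SCCCS1 | intermediate
20 | lithium (4S,6S)-6-decyl-4-{2-[(2R)-2-(tert-butyldimethylsilyloxy)nonyl]-1,3-dithian-2-yl}-5,6-dihydro-4H-pyran-2-olate (4,6-trans) | CCCCCCCCCC[C@H]1C[C@H](C2(SCCCS2)C[C@@H](CCCCCCC)O[Si](C)(C)C(C)(C)C)C=C(O[Li])O1 | intermediate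
21 | (3R,4S,6S)-6-decyl-3-hydroxy-4-{2-[(2R)-2-(tert-butyldimethylsilyloxy)nonyl]-1,3-dithian-2-yl}tetrahydro-2H-pyran-2-one (expected major isomer) | CCCCCCCCCC[C@H]1C[C@H](C2(SCCCS2)C[C@@H](CCCCCCC)O[Si](C)(C)C(C)(C)C)[C@@H](O)C(=O)O1 | intermediate
22 | (4S,6S)-6-decyl-4-{2-[(2R)-2-(tert-butyldimethylsilyloxy)nonyl]-1,3-dithian-2-yl}dihydro-2H-pyran-2,3(4H)-dione | CCCCCCCCCC[C@H]1C[C@H](C2(SCCCS2)C[C@@H](CCCCCCC)O[Si](C)(C)C(C)(C)C)C(=O)C(=O)O1 | intermediate
23 | (6S)-6-decyl-3-hydroxy-4-{2-[(2R)-2-(tert-butyldimethylsilyloxy)nonyl]-1,3-dithian-2-yl}-5,6-dihydro-2H-pyran-2-one | CCCCCCCCCC[C@H]1CC(C2(SCCCS2)C[C@@H](CCCCCCC)O[Si](C)(C)C(C)(C)C)=C(O)C(=O)O1 | intermediate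
24 | (6S)-4-[(3R)-3-(tert-butyldimethylsilyloxy)decanoyl]-6-decyl-3-hydroxy-5,6-dihydro-2H-pyran-2-one | CCCCCCCCCC[C@H]1CC(C(=O)C[C@@H](CCCCCCC)O[Si](C)(C)C(C)(C)C)=C(O)C(=O)O1 | intermediate
25 | (6S)-6-decyl-3-hydroxy-4-[(3R)-3-hydroxydecanoyl]-5,6-dihydro-2H-pyran-2-one | CCCCCCCCCC[C@H]1CC(C(=O)C[C@@H](CCCCCCC)O)=C(O)C(=O)O1 | intermediate
26 | (2R,6S)-6-decyl-2-heptyl-8a-hydroxyhexahydropyrano[3,4-b]pyran-4,8-dione (C4a/C8a not controlled) | CCCCCCCCCC[C@H]1CC2C(=O)C[C@@H](CCCCCCC)OC2(O)C(=O)O1 | intermediate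
27 | (2R,6S)-6-decyl-2-heptyl-2,3,5,6-tetrahydropyrano[3,4-b]pyran-4,8-dione | CCCCCCCCCC[C@H]1CC2=C(O[C@H](CCCCCCC)CC2=O)C(=O)O1 | target

**Totals**
Total step count: 12.
Longest linear sequence: 8 steps (steps 1–4 then 9–12; equally steps 5–8 then 9–12).

**Steps most likely to fail, with fallbacks**

Step 9. The lithiated dithiane is strongly basic and hindered. It may deprotonate the lactone at C5 (leading to ring opening), add 1,2, or leave an enolate too crowded for clean hydroxylation. The fallback makes the C4–C4a bond by SN2 and closes ring A afterwards. It sets out from 13 and from 19 (the anion of 9). Epoxide 13 is ring-expanded with dimethylsulfoxonium methylide (Me3S(O)I, KOt-Bu, t-BuOH, 60 °C) to (2S)-2-decyloxetane F1. Anion 19 opens F1 at its unsubstituted CH2 (BF3·OEt2, THF, −78 °C) to give (3S)-1-{2-[(2R)-2-(tert-butyldimethylsilyloxy)nonyl]-1,3-dithian-2-yl}tridecan-3-ol F2. Acylation with methyl chlorooxoacetate (pyridine, CH2Cl2, 0 °C) gives methyl (3S)-1-{2-[(2R)-2-(tert-butyldimethylsilyloxy)nonyl]-1,3-dithian-2-yl}tridecan-3-yl oxalate F3. Hg(ClO4)2/CaCO3 in aqueous THF then frees the ketone, giving methyl (8R,13S)-8-(tert-butyldimethylsilyloxy)-10-oxotricosan-13-yl oxalate F4. LiN(SiMe3)2 (2.2 equiv, THF, −78 → 0 °C) brings about a Dieckmann-type Claisen cyclisation; only the C4a enolate can close a six-membered ring, so equilibration funnels material to 24, where the fallback rejoins the route. The weak point of this fallback is that the C3 enolate may instead lose the silyloxy group.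

Step 11. The mercuric salt may react with the electron-rich enol of 23, or the hydrolysis may stall at the crowded thioacetal. The fallback changes the order so that the thioacetal is removed before any enol exists. It sets out from 21. Hg(ClO4)2/CaCO3 in aqueous THF gives (3R,4S,6S)-4-[(3R)-3-(tert-butyldimethylsilyloxy)decanoyl]-6-decyl-3-hydroxytetrahydro-2H-pyran-2-one F5. Dess–Martin periodinane (NaHCO3, CH2Cl2, 0 °C) then oxidises the C3 carbinol and gives 24, where the route is rejoined. F5 is a β-hydroxy ketone and must be kept buffered to avoid loss of water across C3–C4.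

Step 12. Acid may eliminate the C2 oxygen to an enone (which would scramble C2 on re-addition), or the hemiketal 26 may not dehydrate. The fallback closes ring B by conjugate addition–elimination on a vinylogous ester instead. It sets out from 24. Me3SiCHN2 (MeOH–PhMe, 0 °C) methylates the acidic enol to give (6S)-4-[(3R)-3-(tert-butyldimethylsilyloxy)decanoyl]-6-decyl-3-methoxy-5,6-dihydro-2H-pyran-2-one F6. CF3CO2H in wet CH2Cl2 (rt) then removes the silyl group, and the freed C2 hydroxyl displaces methanol from the β-methoxy enone (6-endo oxa-Michael addition, then loss of MeOH), giving 27 directly.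

**Further compounds**

F1 | step 9 | (2S)-2-decyloxetane | CCCCCCCCCC[C@H]1CCO1
F2 | step 9 | (3S)-1-{2-[(2R)-2-(tert-butyldimethylsilyloxy)nonyl]-1,3-dithian-2-yl}tridecan-3-ol | CCCCCCCCCC[C@H](O)CCC1(SCCCS1)C[C@@H](CCCCCCC)O[Si](C)(C)C(C)(C)C
F3 | step 9 | methyl (3S)-1-{2-[(2R)-2-(tert-butyldimethylsilyloxy)nonyl]-1,3-dithian-2-yl}tridecan-3-yl oxalate | CCCCCCCCCC[C@H](OC(=O)C(=O)OC)CCC1(SCCCS1)C[C@@H](CCCCCCC)O[Si](C)(C)C(C)(C)C
F4 | step 9 | methyl (8R,13S)-8-(tert-butyldimethylsilyloxy)-10-oxotricosan-13-yl oxalate | CCCCCCCCCC[C@H](OC(=O)C(=O)OC)CCC(=O)C[C@@H](CCCCCCC)O[Si](C)(C)C(C)(C)C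
F5 | step 11 | (3R,4S,6S)-4-[(3R)-3-(tert-butyldimethylsilyloxy)decanoyl]-6-decyl-3-hydroxytetrahydro-2H-pyran-2-one | CCCCCCCCCC[C@H]1C[C@H](C(=O)C[C@@H](CCCCCCC)O[Si](C)(C)C(C)(C)C)[C@@H](O)C(=O)O1
F6 | step 12 | (6S)-4-[(3R)-3-(tert-butyldimethylsilyloxy)decanoyl]-6-decyl-3-methoxy-5,6-dihydro-2H-pyran-2-one | CCCCCCCCCC[C@H]1CC(C(=O)C[C@@H](CCCCCCC)O[Si](C)(C)C(C)(C)C)=C(OC)C(=O)O1
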